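**Plan**
- Retrosynthesis: the two phenolic C–O bonds of ring B (C3'–O and C5'–O) are cut first, to C–B bonds and then to the C–H bonds of a 4'-methoxyflavone.
- Ring C is then cut at O1–C2 and C4–C4a, giving symmetric 2,5-dimethoxybenzene-1,3-diol and ethyl 3-(4-methoxyphenyl)-3-oxopropanoate; the C5–O bond of that diol is cut back to a C–H bond of protected 2-methoxyresorcinol.
- Forward: ring A receives its fourth oxygen by borylation/oxidation (steps 1–4), ring C is closed by thermal condensation (step 5), and ring B is oxygenated twice at the end (steps 6–7).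
- Enabling feature: in the 4'-methoxyflavone, C3'–H and C5'–H of ring B have a single small ortho neighbour (the 4'-OMe). C3–H of ring C and C6–H of ring A each lie between two substituents, and C2'–H/C6'–H are ortho to the chromone attached at C1'.
- Stereochemistry: the target has no stereocentre and no double-bond isomerism, so nothing has to be set.

Key step: step 6

Remark: flavone numbering is used throughout; 2-methoxybenzene-1,3-diol, the ketoester 8 and bis(pinacolato)diboron are taken as commercial.

**Step 1**
Reactants: 1 2-methoxybenzene-1,3-diol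
Product: 2 2-methoxy-1,3-bis(methoxymethoxy)benzene
Conditions: MOMCl (2.5 equiv), i-Pr2NEt (3 equiv), CH2Cl2, 0 °C to rt
Reagents that add atoms: chloromethyl methyl ether, COCCl
Why: Williamson-type O-alkylation (methoxymethyl ether protection) of the two equivalent phenols with a reactive α-chloro ether should be clean, and the acetals tolerate the basic and oxidative steps that follow.

**Step 2**
Reactants: 2 2-methoxy-1,3-bis(methoxymethoxy)benzene; 3 bis(pinacolato)diboron
Product: 5 4-methoxy-3,5-bis(methoxymethoxy)phenol, via aryl pinacol boronate 4 (not isolated)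
Conditions: 3 (0.6 equiv), [Ir(OMe)(cod)]2 (1 mol %), 4,4'-di-tert-butyl-2,2'-bipyridine (2 mol %), THF, 80 °C; then 30% aq H2O2, 2 M NaOH, 0 °C to rt
Reagents that add atoms: hydrogen peroxide, OO
Why: Iridium-catalysed sterically controlled C–H borylation of a 1,2,3-trisubstituted benzene should go only to C5, the one C–H without an ortho substituent, and alkaline peroxide oxidation of the boronate (aryl shift from boron to oxygen) gives the phenol in the same flask with the base-stable acetals untouched.

**Step 3**
Reactants: 5 4-methoxy-3,5-bis(methoxymethoxy)phenol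
Product: 6 2,5-dimethoxy-1,3-bis(methoxymethoxy)benzene
Conditions: MeI (1.5 equiv), K2CO3, acetone, reflux
Reagents that add atoms: iodomethane, CI
Why: Williamson ether synthesis on the only free phenol, which is unhindered because it is flanked by two C–H positions.

**Step 4**
Reactants: 6 2,5-dimethoxy-1,3-bis(methoxymethoxy)benzene
Product: 7 2,5-dimethoxybenzene-1,3-diol
Conditions: conc. HCl (cat.), MeOH, 50 °C
Reagents that add atoms: none
Why: Acid-catalysed acetal cleavage (transacetalisation) in methanol removes both methoxymethyl groups; the solvent traps the methoxymethyl cation as dimethoxymethane before it can alkylate the electron-rich ring, and aryl methyl ethers are stable to dilute acid.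

**Step 5**
Reactants: 7 2,5-dimethoxybenzene-1,3-diol; 8 ethyl 3-(4-methoxyphenyl)-3-oxopropanoate
Product: 10 7-hydroxy-5,8-dimethoxy-2-(4-methoxyphenyl)-4H-chromen-4-one, via aryl 1,3-diketone 9 (not isolated)
Conditions: 8 (2 equiv), neat melt, 240–250 °C, N2 sweep (EtOH and H2O driven off)
Reagents that add atoms: none
Why: Mentzer pyrone synthesis (thermal flavone variant of the Simonis condensation): the ketoester loses ethanol to an aroylketene that C-acylates the phloroglucinol-like ring at C4 (equivalent to C6) to give diketone 9, whose ortho hydroxyl closes ring C by cyclodehydration; since 7 is symmetric only one flavone can form, and the remaining hydroxyl becomes the 7-OH.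

**Step 6**
Reactants: 10 7-hydroxy-5,8-dimethoxy-2-(4-methoxyphenyl)-4H-chromen-4-one; 3 bis(pinacolato)diboron
Product: 13 7-hydroxy-5,8-dimethoxy-2-[4-methoxy-3,5-bis(4,4,5,5-tetramethyl-1,3,2-dioxaborolan-2-yl)phenyl]-4H-chromen-4-one, via 7-O-boryl flavone 11 (not isolated), via tris(boryl) flavone 12 (not isolated)
Conditions: [Ir(OMe)(cod)]2 (3 mol %), 3,4,7,8-tetramethyl-1,10-phenanthroline (6 mol %), HBpin (1.2 equiv), THF, rt (H2 off); then 3 (3 equiv), 80 °C, sealed; aq NH4Cl work-up
Reagents that add atoms: none
Why: The precatalyst and B2pin2 form a phenanthroline-ligated tris(boryl) complex of trivalent iridium that cleaves an aryl C–H bond by oxidative addition to a pentavalent iridium aryl hydride, and reductive elimination forms the C–B bond while B2pin2 or HBpin regenerates the tris(boryl). The closest known reaction type is the sterically governed iridium-catalysed borylation of 1,4-disubstituted arenes ortho to the smaller substituent, here run twice on the same ring. No ring is closed and no stereocentre is formed. The step needs site selectivity for C3'–H and C5'–H, and the substrate secures it: C3–H lies between the C2 aryl group and the C4 carbonyl, C6–H lies between the 5-methoxy group and the 7-O-boronate, and C2'–H/C6'–H are ortho to the chromone ring, so only the two C–H bonds whose single ortho neighbour is the small 4'-methoxy group remain accessible. Prior O-borylation of the acidic 7-OH with HBpin keeps the phenol from consuming the catalyst, and the O–B bond is hydrolysed on aqueous work-up. The second borylation, next to a methoxy group already buttressed by one boronate, should be the slow event, which is why excess B2pin2, the long-lived tetramethylphenanthroline catalyst and 80 °C are chosen.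

**Step 7**
Reactants: 13 7-hydroxy-5,8-dimethoxy-2-[4-methoxy-3,5-bis(4,4,5,5-tetramethyl-1,3,2-dioxaborolan-2-yl)phenyl]-4H-chromen-4-one
Product: 14 2-(3,5-dihydroxy-4-methoxyphenyl)-7-hydroxy-5,8-dimethoxy-4H-chromen-4-one
Conditions: NaBO3·4H2O (6 equiv), THF/H2O (1:1), rt; then dilute HCl to pH 5
Reagents that add atoms: sodium perborate (used as the tetrahydrate), [Na+].[O-]OB=O
Why: Oxidation of aryl boronates to phenols by peroxoborate (peroxide addition to boron, aryl migration from boron to oxygen, hydrolysis of the borate ester) is general, and the mild pH of perborate should spare the pyranone ring and the three methyl ethers.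

**Compound list**
1 | 2-methoxybenzene-1,3-diol | COc1c(O)cccc1O | starting material
2 | 2-methoxy-1,3-bis(methoxymethoxy)benzene | COCOc1cccc(OCOC)c1OC | intermediate
3 | bis(pinacolato)diboron | CC1(C)OB(OC1(C)C)B1OC(C)(C)C(C)(C)O1 | starting material
4 | 2-[4-methoxy-3,5-bis(methoxymethoxy)phenyl]-4,4,5,5-tetramethyl-1,3,2-dioxaborolane | COCOc1cc(B2OC(C)(C)C(C)(C)O2)cc(OCOC)c1OC | intermediate (not isolated)
5 | 4-methoxy-3,5-bis(methoxymethoxy)phenol | COCOc1cc(O)cc(OCOC)c1OC | intermediate
6 | 2,5-dimethoxy-1,3-bis(methoxymethoxy)benzene | COCOc1cc(OC)cc(OCOC)c1OC | intermediate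
7 | 2,5-dimethoxybenzene-1,3-diol | COc1cc(O)c(OC)c(O)c1 | intermediate
8 | ethyl 3-(4-methoxyphenyl)-3-oxopropanoate | CCOC(=O)CC(=O)c1ccc(OC)cc1 | starting material
9 | 1-(2,4-dihydroxy-3,6-dimethoxyphenyl)-3-(4-methoxyphenyl)propane-1,3-dione | COc1ccc(cc1)C(=O)CC(=O)c1c(O)c(OC)c(O)cc1OC | intermediate (not isolated)
10 | 7-hydroxy-5,8-dimethoxy-2-(4-methoxyphenyl)-4H-chromen-4-one | COc1ccc(-c2cc(=O)c3c(OC)cc(O)c(OC)c3o2)cc1 | intermediate
11 | 5,8-dimethoxy-2-(4-methoxyphenyl)-7-[(4,4,5,5-tetramethyl-1,3,2-dioxaborolan-2-yl)oxy]-4H-chromen-4-one | COc1ccc(-c2cc(=O)c3c(OC)cc(OB4OC(C)(C)C(C)(C)O4)c(OC)c3o2)cc1 | intermediate (not isolated)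
12 | 5,8-dimethoxy-2-[4-methoxy-3,5-bis(4,4,5,5-tetramethyl-1,3,2-dioxaborolan-2-yl)phenyl]-7-[(4,4,5,5-tetramethyl-1,3,2-dioxaborolan-2-yl)oxy]-4H-chromen-4-one | COc1c(B2OC(C)(C)C(C)(C)O2)cc(-c2cc(=O)c3c(OC)cc(OB4OC(C)(C)C(C)(C)O4)c(OC)c3o2)cc1B1OC(C)(C)C(C)(C)O1 | intermediate (not isolated)
13 | 7-hydroxy-5,8-dimethoxy-2-[4-methoxy-3,5-bis(4,4,5,5-tetramethyl-1,3,2-dioxaborolan-2-yl)phenyl]-4H-chromen-4-one | COc1c(B2OC(C)(C)C(C)(C)O2)cc(-c2cc(=O)c3c(OC)cc(O)c(OC)c3o2)cc1B1OC(C)(C)C(C)(C)O1 | intermediate
14 | 2-(3,5-dihydroxy-4-methoxyphenyl)-7-hydroxy-5,8-dimethoxy-4H-chromen-4-one | COc1c(O)cc(-c2cc(=O)c3c(OC)cc(O)c(OC)c3o2)cc1O | target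

**Step count**
Total steps: 7. Longest linear sequence: 7 steps (1 to 14).

**Steps most likely to fail**

Step 6. The second C–H borylation may stall once one boronate is in place, because the 4'-methoxy group is then pushed toward the remaining C–H bond; the catalyst could die before the mono-borylated material is consumed. The fallback sets out from 7 and comes back at 13, bringing the two ring B handles in as bromides.
- Crossed Claisen condensation of commercial methyl 3,5-dibromo-4-methoxybenzoate with the lithium enolate of ethyl acetate (LiN(SiMe3)2, THF, −78 °C) should give ethyl 3-(3,5-dibromo-4-methoxyphenyl)-3-oxopropanoate F1.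
- Thermal Mentzer condensation of F1 with 7 under the conditions of step 5 should pass through 1-(3,5-dibromo-4-methoxyphenyl)-3-(2,4-dihydroxy-3,6-dimethoxyphenyl)propane-1,3-dione F2, not isolated, to 2-(3,5-dibromo-4-methoxyphenyl)-7-hydroxy-5,8-dimethoxy-4H-chromen-4-one F3.
- Twofold Miyaura borylation of F3 with 3 (PdCl2(dppf), KOAc, dioxane, 90 °C) should then deliver 13, after which step 7 follows unchanged.

Step 5. In the melt, O-acylation followed by Pechmann-type closure to a 4-arylcoumarin, or thermal decomposition of the electron-rich diol, may compete with flavone formation. The fallback sets out from 7 and comes back at 9 and then 10, building the diketone stepwise at low temperature in the manner of a Baker–Venkataraman sequence.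
- Friedel–Crafts acetylation of 7 (AcOH, BF3·OEt2, 80 °C) should give 1-(2,4-dihydroxy-3,6-dimethoxyphenyl)ethan-1-one F4.
- Its polylithiated form (LiN(SiMe3)2, 4 equiv, THF, −78 °C) is C-aroylated with 4-methoxybenzoyl chloride to give diketone 9, now isolated.
- Cyclodehydration (cat. H2SO4, AcOH, 95 °C) should give 10.

Step 7. Oxidative degradation of the electron-rich triphenol, base-induced opening of the pyranone ring or protodeboronation may erode the final oxidation. The fallback sets out from 7 and comes back at 14, carrying the ring B oxygens as benzyl ethers from the start.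
- Benzylation of commercial methyl 3,5-dihydroxy-4-methoxybenzoate (BnBr, K2CO3, DMF) should give methyl 3,5-bis(benzyloxy)-4-methoxybenzoate F5.
- Claisen condensation with the lithium enolate of ethyl acetate (LiN(SiMe3)2, THF, −78 °C) should give ethyl 3-[3,5-bis(benzyloxy)-4-methoxyphenyl]-3-oxopropanoate F6.
- Thermal condensation of F6 with 7 as in step 5 should pass through 1-[3,5-bis(benzyloxy)-4-methoxyphenyl]-3-(2,4-dihydroxy-3,6-dimethoxyphenyl)propane-1,3-dione F7, not isolated, to 2-[3,5-bis(benzyloxy)-4-methoxyphenyl]-7-hydroxy-5,8-dimethoxy-4H-chromen-4-one F8.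
- Hydrogenolysis (H2, Pd/C, EtOAc/MeOH, rt) should give 14.

**Further compounds**
F1 | step 6 | ethyl 3-(3,5-dibromo-4-methoxyphenyl)-3-oxopropanoate | CCOC(=O)CC(=O)c1cc(Br)c(OC)c(Br)c1
F2 | step 6 | 1-(3,5-dibromo-4-methoxyphenyl)-3-(2,4-dihydroxy-3,6-dimethoxyphenyl)propane-1,3-dione | COc1c(Br)cc(cc1Br)C(=O)CC(=O)c1c(O)c(OC)c(O)cc1OC
F3 | step 6 | 2-(3,5-dibromo-4-methoxyphenyl)-7-hydroxy-5,8-dimethoxy-4H-chromen-4-one | COc1c(Br)cc(-c2cc(=O)c3c(OC)cc(O)c(OC)c3o2)cc1Br
F4 | step 5 | 1-(2,4-dihydroxy-3,6-dimethoxyphenyl)ethan-1-one | CC(=O)c1c(O)c(OC)c(O)cc1OC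
F5 | step 7 | methyl 3,5-bis(benzyloxy)-4-methoxybenzoate | COC(=O)c1cc(OCc2ccccc2)c(OC)c(OCc2ccccc2)c1
F6 | step 7 | ethyl 3-[3,5-bis(benzyloxy)-4-methoxyphenyl]-3-oxopropanoate | CCOC(=O)CC(=O)c1cc(OCc2ccccc2)c(OC)c(OCc2ccccc2)c1
F7 | step 7 | 1-[3,5-bis(benzyloxy)-4-methoxyphenyl]-3-(2,4-dihydroxy-3,6-dimethoxyphenyl)propane-1,3-dione | COc1c(OCc2ccccc2)cc(cc1OCc1ccccc1)C(=O)CC(=O)c1c(O)c(OC)c(O)cc1OC
F8 | step 7 | 2-[3,5-bis(benzyloxy)-4-methoxyphenyl]-7-hydroxy-5,8-dimethoxy-4H-chromen-4-one | COc1c(OCc2ccccc2)cc(-c2cc(=O)c3c(OC)cc(O)c(OC)c3o2)cc1OCc1ccccc1
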